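Rings A and D are 6,6-dimethylcyclohexa-2,4-dienones. Numbering each from the carbonyl C1 to the gem-dimethyl carbon C6, the oxygenated two-carbon unit C2–C3(O) sits between C1 and the bridge-bearing C4. This unit is removed as ethoxyacetylene, leaving C1, C4, C5 and C6 as a 3-ethoxy-4,4-dimethylcyclobutenone. The precursor is thus a bis(cyclobutenone) linked by CH2 groups to a hexamethoxydiarylmethane (rings B and C). Heating with the alkyne should insert C2–C3 into the C1–C4 bond of both four-membered rings at once (ring opening, [2+2], ring opening, 6π closure). Enol ether hydrolysis, fourfold propionylation and ether cleavage finish the route.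

Key step: step 7

Remark: the triketone rings are drawn as the dienol tautomer of the target; the molecule is built with twofold symmetry, so every step from step 3 on acts on two equivalent sites (step 9 on four) and uses up the stated equivalents, the first equivalent standing under Reactants and the further ones under Reagents that add atoms; in step 7 the two arms react independently and the unisolated intermediates are drawn with both arms at the same stage; iminium salts, boron chelates, enol esters and borate esters that are hydrolysed only in the aqueous work-up of steps 4, 9 and 10 count as bound forms of the product.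

Step 1
Reactants: 1 isobutyryl chloride; 2 ethoxyacetylene
Product: 4 3-ethoxy-4,4-dimethylcyclobut-2-en-1-one, via dimethylketene 3 (not isolated)
Conditions: Et3N, hexanes–Et2O, rt to 40 °C
Reagents that add atoms: none
Why: In situ dehydrochlorination gives dimethylketene, which should undergo the polarity-controlled ketene–ynol ether [2+2] cycloaddition (nucleophilic CH carbon of the alkyne to the ketene carbonyl carbon) to give the 3-alkoxycyclobutenone.

Step 2
Reactants: 4 3-ethoxy-4,4-dimethylcyclobut-2-en-1-one
Product: 5 3-hydroxy-4,4-dimethylcyclobut-2-en-1-one (enol of 2,2-dimethylcyclobutane-1,3-dione)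
Conditions: 1 M HCl, THF, 0 °C to rt
Reagents that add atoms: water, O
Why: Vinylogous ester hydrolysis under cold dilute acid, which should leave the four-membered ring intact and give the acidic enol of the 1,3-dione.

Step 3
Reactants: 6 1,3,5-trimethoxybenzene (two equivalents are built in, used in excess); 7 formaldehyde (one equivalent, used as paraformaldehyde)
Product: 8 bis(2,4,6-trimethoxyphenyl)methane
Conditions: (CH2O)n (limiting), 6 (excess), HCl (cat.), AcOH, rt
Reagents that add atoms: 1,3,5-trimethoxybenzene (second equivalent of 6), COc1cc(OC)cc(OC)c1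
Why: Acid-catalysed hydroxymethylation of one arene followed by Friedel–Crafts alkylation of a second, highly nucleophilic arene joins two molecules of 6 through one formaldehyde carbon with loss of water; the excess of arene should hold back further bridging.

Step 4
Reactants: 8 bis(2,4,6-trimethoxyphenyl)methane
Product: 9 3,3'-methylenebis(2,4,6-trimethoxybenzaldehyde)
Conditions: POCl3 (2.5 equiv), DMF, 0 to 60 °C; then aq. NaOAc
Reagents that add atoms: N,N-dimethylformamide (two equivalents), CN(C)C=O; water (two equivalents), O
Why: Vilsmeier–Haack formylation; once a ring carries an iminium group it is deactivated, so each ring should be formylated once, at either of its two equivalent free positions.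

Step 5
Reactants: 9 3,3'-methylenebis(2,4,6-trimethoxybenzaldehyde); 5 3-hydroxy-4,4-dimethylcyclobut-2-en-1-one (two equivalents are built in, one per aldehyde group)
Product: 11 bis{3-[(2-hydroxy-3,3-dimethyl-4-oxocyclobut-1-en-1-yl)methyl]-2,4,6-trimethoxyphenyl}methane, via bis(arylidenedione) 10 (not isolated)
Conditions: 5 (2.2 equiv), Hantzsch ester (diethyl 2,6-dimethyl-1,4-dihydropyridine-3,5-dicarboxylate, 2.2 equiv), L-proline (cat.), CH2Cl2, rt to 40 °C
Reagents that add atoms: 3-hydroxy-4,4-dimethylcyclobut-2-en-1-one (second equivalent of 5), OC1=CC(=O)C1(C)C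
Why: Three-component reductive alkylation of a cyclic 1,3-dione at both aldehyde groups: Knoevenagel condensation at the only C–H of the enolised dione gives the arylidenedione 10, which is reduced at once by conjugate hydride transfer from the Hantzsch ester, so that no 2,4,6-trimethoxybenzylic halide or cation has to be made.

Step 6
Reactants: 11 bis{3-[(2-hydroxy-3,3-dimethyl-4-oxocyclobut-1-en-1-yl)methyl]-2,4,6-trimethoxyphenyl}methane
Product: 12 bis{3-[(2-ethoxy-3,3-dimethyl-4-oxocyclobut-1-en-1-yl)methyl]-2,4,6-trimethoxyphenyl}methane
Conditions: Et3OBF4 (2.5 equiv), iPr2NEt, CH2Cl2, 0 °C to rt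
Reagents that add atoms: triethyloxonium tetrafluoroborate (two equivalents), CC[O+](CC)CC.F[B-](F)(F)F
Why: O-Alkylation of a vinylogous carboxylate by a Meerwein salt (hard electrophile, attack at oxygen); the two carbonyl groups of each dione are equivalent, so a single enol ether should form on each arm.

Step 7
Reactants: 12 bis{3-[(2-ethoxy-3,3-dimethyl-4-oxocyclobut-1-en-1-yl)methyl]-2,4,6-trimethoxyphenyl}methane; 2 ethoxyacetylene (two equivalents are built in, one per cyclobutenone, used in excess)
Product: 16 bis{3-[(2,6-diethoxy-3,3-dimethyl-4-oxocyclohexa-1,5-dien-1-yl)methyl]-2,4,6-trimethoxyphenyl}methane, via bis(vinylketene) 13 (not isolated), via bis(4-alkenylcyclobutenone) 14 (not isolated), via bis(dienylketene) 15 (not isolated)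
Conditions: ethoxyacetylene (excess, added in portions), PhMe, sealed tube, 95 °C
Reagents that add atoms: ethoxyacetylene (second equivalent of 2), C#COCC
Why: Proposed new method: each 3-ethoxy-4,4-dimethylcyclobutenone should open reversibly (thermal 4π electrocyclic cleavage of the C1–C6 bond, final-ring numbering) to the vinylketene 13, whose C1=C4 ketene bond takes up one molecule of ethoxyacetylene in a [2+2] cycloaddition to give the 4-alkenylcyclobutenone 14; a second 4π opening (cleaving C1–C4) gives the dienylketene 15, and the isomer with the ketenyl CH and the alkenyl group cis closes by 6π electrocyclization. The closest known reaction type is the Danheiser benzannulation of cyclobutenones with alkoxy- or siloxyalkynes to resorcinol ethers; it is new here because C6 is quaternary, so that no tautomerisation to a phenol can follow and the cascade must end at the cyclohexa-2,4-dienone, the form to which 6,6-disubstituted dienylketenes are known to revert thermally. Each of the two six-membered rings is thus closed by a 6π electrocyclic ring closure forming C1–C6, after the [2+2] step has made C1–C2 and C3–C4. No stereocentre remains in 16, since the quaternary carbon of 14 is transient and becomes sp2 again. The one selectivity needed is the regiochemistry of the ketene–alkyne [2+2] step, which the polarity of the ynol ether secures: its nucleophilic CH carbon bonds to the electrophilic ketene carbon C1 and the ethoxy-bearing carbon to C4, next to the bridge. Side reactions are limited by the substrate and the conditions: both positions ortho to each benzylic CH2 carry methoxy groups, so no aromatic C–H can reach the ketenes, reversible ring opening funnels the unproductive dienylketene isomer back, and the alkyne is kept in excess below the temperature of its retro-ene fragmentation.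

Step 8
Reactants: 16 bis{3-[(2,6-diethoxy-3,3-dimethyl-4-oxocyclohexa-1,5-dien-1-yl)methyl]-2,4,6-trimethoxyphenyl}methane
Product: 17 bis{3-[(2,6-dihydroxy-3,3-dimethyl-4-oxocyclohexa-1,5-dien-1-yl)methyl]-2,4,6-trimethoxyphenyl}methane
Conditions: 2 M HCl, THF, 45 °C
Reagents that add atoms: water (four equivalents), O
Why: Acid hydrolysis of the four vinylogous-ester enol ethers to the enolised cyclohexane-1,3,5-trione (filicinic acid type) rings; aryl methyl ethers and the CH2 bridges should be stable to dilute acid.

Step 9
Reactants: 17 bis{3-[(2,6-dihydroxy-3,3-dimethyl-4-oxocyclohexa-1,5-dien-1-yl)methyl]-2,4,6-trimethoxyphenyl}methane; 18 propionic anhydride (four equivalents are consumed, one per ring, used in excess)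
Product: 19 bis{3-[(2,6-dihydroxy-3,3-dimethyl-4-oxo-5-propanoylcyclohexa-1,5-dien-1-yl)methyl]-2,4,6-trimethoxy-5-propanoylphenyl}methane
Conditions: (EtCO)2O (excess), BF3·OEt2, CH2Cl2, 0 to 40 °C; then aq. NaOAc, MeOH, rt
Reagents that add atoms: propionic anhydride (three further equivalents of 18), CCC(=O)OC(=O)CC
Why: BF3-promoted acylation by the anhydride, one propionyl group per molecule of anhydride, as Friedel–Crafts acylation at the one free position of each trimethoxyarene ring and as C-acylation at the one free CH of each enolised triketone ring (enol esters being funnelled to the chelated C-acyl triketone); these four carbons are the only unsubstituted ones, and no free phenol is present that could be O-acylated or cyclise onto a triketone.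

Step 10
Reactants: 19 bis{3-[(2,6-dihydroxy-3,3-dimethyl-4-oxo-5-propanoylcyclohexa-1,5-dien-1-yl)methyl]-2,4,6-trimethoxy-5-propanoylphenyl}methane
Product: 20 bis{3-[(2,6-dihydroxy-3,3-dimethyl-4-oxo-5-propanoylcyclohexa-1,5-dien-1-yl)methyl]-2,4,6-trihydroxy-5-propanoylphenyl}methane (target)
Conditions: BBr3 (excess), CH2Cl2, −78 °C to rt; then MeOH, H2O
Reagents that add atoms: none
Why: Lewis acid ether cleavage (O-complexation, then bromide attack at methyl) of all six aryl methyl ethers, run cold; the acyl groups, installed first, should make the phloroglucinol rings less prone to ipso protonation and loss of a CH2 bridge.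

Compound list
1 | isobutyryl chloride (2-methylpropanoyl chloride) | CC(C)C(Cl)=O | starting material
2 | ethoxyacetylene (ethoxyethyne) | C#COCC | starting material
3 | dimethylketene (2-methylprop-1-en-1-one) | CC(C)=C=O | intermediate
4 | 3-ethoxy-4,4-dimethylcyclobut-2-en-1-one | CCOC1=CC(=O)C1(C)C | intermediate
5 | 3-hydroxy-4,4-dimethylcyclobut-2-en-1-one (enol of 2,2-dimethylcyclobutane-1,3-dione) | OC1=CC(=O)C1(C)C | intermediate
6 | 1,3,5-trimethoxybenzene | COc1cc(OC)cc(OC)c1 | starting material
7 | formaldehyde | C=O | starting material
8 | bis(2,4,6-trimethoxyphenyl)methane | COc1cc(OC)c(Cc2c(OC)cc(OC)cc2OC)c(OC)c1 | intermediate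
9 | 3,3'-methylenebis(2,4,6-trimethoxybenzaldehyde) | COc1cc(OC)c(Cc2c(OC)cc(OC)c(C=O)c2OC)c(OC)c1C=O | intermediate
10 | bis{3-[(3,3-dimethyl-2,4-dioxocyclobutylidene)methyl]-2,4,6-trimethoxyphenyl}methane (bis(arylidenedione), not isolated) | COc1cc(OC)c(Cc2c(OC)cc(OC)c(C=C3C(=O)C(C)(C)C3=O)c2OC)c(OC)c1C=C1C(=O)C(C)(C)C1=O | intermediate
11 | bis{3-[(2-hydroxy-3,3-dimethyl-4-oxocyclobut-1-en-1-yl)methyl]-2,4,6-trimethoxyphenyl}methane | COc1cc(OC)c(Cc2c(OC)cc(OC)c(CC3=C(O)C(C)(C)C3=O)c2OC)c(OC)c1CC1=C(O)C(C)(C)C1=O | intermediate
12 | bis{3-[(2-ethoxy-3,3-dimethyl-4-oxocyclobut-1-en-1-yl)methyl]-2,4,6-trimethoxyphenyl}methane (precursor of the key step) | COc1cc(OC)c(Cc2c(OC)cc(OC)c(CC3=C(OCC)C(C)(C)C3=O)c2OC)c(OC)c1CC1=C(OCC)C(C)(C)C1=O | intermediate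
13 | bis{3-[2-(1-ethoxy-2-methylprop-1-en-1-yl)-3-oxoprop-2-en-1-yl]-2,4,6-trimethoxyphenyl}methane (bis(vinylketene), not isolated) | COc1cc(OC)c(Cc2c(OC)cc(OC)c(CC(=C=O)C(OCC)=C(C)C)c2OC)c(OC)c1CC(=C=O)C(OCC)=C(C)C | intermediate
14 | bis(3-{[2-ethoxy-1-(1-ethoxy-2-methylprop-1-en-1-yl)-4-oxocyclobut-2-en-1-yl]methyl}-2,4,6-trimethoxyphenyl)methane (bis(4-alkenylcyclobutenone), not isolated; mixture of stereoisomers at the two transient quaternary carbons) | COc1cc(OC)c(Cc2c(OC)cc(OC)c(CC3(C(OCC)=C(C)C)C(=O)C=C3OCC)c2OC)c(OC)c1CC1(C(OCC)=C(C)C)C(=O)C=C1OCC | intermediate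
15 | bis{3-[(2E)-3-ethoxy-2-(1-ethoxy-2-methylprop-1-en-1-yl)-5-oxopenta-2,4-dien-1-yl]-2,4,6-trimethoxyphenyl}methane (bis(dienylketene), not isolated; ketenyl CH cis to the alkenyl group) | COc1cc(OC)c(Cc2c(OC)cc(OC)c(C/C(=C(OCC)/C=C=O)C(OCC)=C(C)C)c2OC)c(OC)c1C/C(=C(OCC)/C=C=O)C(OCC)=C(C)C | intermediate
16 | bis{3-[(2,6-diethoxy-3,3-dimethyl-4-oxocyclohexa-1,5-dien-1-yl)methyl]-2,4,6-trimethoxyphenyl}methane (product of the key step) | COc1cc(OC)c(Cc2c(OC)cc(OC)c(CC3=C(OCC)C(C)(C)C(=O)C=C3OCC)c2OC)c(OC)c1CC1=C(OCC)C(C)(C)C(=O)C=C1OCC | intermediate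
17 | bis{3-[(2,6-dihydroxy-3,3-dimethyl-4-oxocyclohexa-1,5-dien-1-yl)methyl]-2,4,6-trimethoxyphenyl}methane | COc1cc(OC)c(Cc2c(OC)cc(OC)c(CC3=C(O)C(C)(C)C(=O)C=C3O)c2OC)c(OC)c1CC1=C(O)C(C)(C)C(=O)C=C1O | intermediate
18 | propionic anhydride | CCC(=O)OC(=O)CC | starting material
19 | bis{3-[(2,6-dihydroxy-3,3-dimethyl-4-oxo-5-propanoylcyclohexa-1,5-dien-1-yl)methyl]-2,4,6-trimethoxy-5-propanoylphenyl}methane | CCC(=O)C1=C(O)C(Cc2c(OC)c(Cc3c(OC)c(CC4=C(O)C(C)(C)C(=O)C(C(=O)CC)=C4O)c(OC)c(C(=O)CC)c3OC)c(OC)c(C(=O)CC)c2OC)=C(O)C(C)(C)C1=O | intermediate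
20 | bis{3-[(2,6-dihydroxy-3,3-dimethyl-4-oxo-5-propanoylcyclohexa-1,5-dien-1-yl)methyl]-2,4,6-trihydroxy-5-propanoylphenyl}methane (no stereocentre) | CCC(=O)C1=C(O)C(Cc2c(O)c(Cc3c(O)c(CC4=C(O)C(C)(C)C(=O)C(C(=O)CC)=C4O)c(O)c(C(=O)CC)c3O)c(O)c(C(=O)CC)c2O)=C(O)C(C)(C)C1=O | target

Total step count: 10.
Longest linear sequence: 8 steps (steps 3 to 10 from compound 6; equally steps 1, 2 and 5 to 10 from compound 1).

Steps most likely to fail

Step 7. The cyclobutenone may not open below the temperature at which ethoxyacetylene loses ethylene, so that the alkyne is consumed before the vinylketene forms. The vinylketene may also escape by a 1,5-hydrogen shift from one of its methyl groups or by dimerisation, and one arm may react while the other decomposes. The fallback uses known chemistry and sets out from dialdehyde 9. A three-component reductive alkylation of 9 with a large excess of purchased filicinic acid (2,2-dimethylcyclohexane-1,3,5-trione, CC1(C)C(=O)CC(=O)CC1=O), Hantzsch ester and catalytic L-proline in CH2Cl2 would pass through the bis(arylidene) triketone F1, which is reduced in the flask. This should give 17 directly, where the route is rejoined. The excess of the trione is meant to keep its second CH2 group from reacting with another aldehyde.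

Step 5. The condensation may be slow at the doubly ortho-substituted aldehydes, a second dione may add to the arylidene intermediate in a Michael reaction, and the amine catalyst may open the strained dione. The fallback again sets out from 9. Reduction with NaBH4 in MeOH–THF would give the bis(benzylic alcohol) F2. Stirring this diol with an excess of 5 and catalytic TsOH in MeNO2 at rt should ionise the 2,4,6-trimethoxybenzylic alcohols and let the enol carbon of 5 capture each cation (acid-catalysed dehydrative benzylation of a 1,3-dione). The excess of 5 and dilution are meant to outrun attack by the free aryl position of a second molecule. The route is rejoined at 11.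

Step 9. The acylium ion may attack a bridge-bearing aryl carbon and expel a benzylic cation (bridge cleavage), the crowded aryl positions may be acylated incompletely, and methyl ethers next to the new ketones may be partly lost. The fallback sets out from 17 and separates the two kinds of acylation. Propionic acid, DCC and DMAP in CH2Cl2 (O-acylation followed by DMAP-mediated O-to-C acyl shift) would acylate only the triketone rings and give the bis(propionyl triketone) with free aryl positions F3. The two aryl positions would then be acylated with propionyl chloride and SnCl4 in CH2Cl2 at −20 °C, a milder Friedel–Crafts system, to rejoin the route at 19.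

Further compounds
F1 | step 7 | bis{3-[(3,3-dimethyl-2,4,6-trioxocyclohexylidene)methyl]-2,4,6-trimethoxyphenyl}methane (alkene geometry not defined, either isomer is reduced to 17) | COc1cc(OC)c(Cc2c(OC)cc(OC)c(C=C3C(=O)CC(=O)C(C)(C)C3=O)c2OC)c(OC)c1C=C1C(=O)CC(=O)C(C)(C)C1=O
F2 | step 5 | [methylenebis(2,4,6-trimethoxy-3,1-phenylene)]dimethanol | COc1cc(OC)c(Cc2c(OC)cc(OC)c(CO)c2OC)c(OC)c1CO
F3 | step 9 | bis{3-[(2,6-dihydroxy-3,3-dimethyl-4-oxo-5-propanoylcyclohexa-1,5-dien-1-yl)methyl]-2,4,6-trimethoxyphenyl}methane | CCC(=O)C1=C(O)C(Cc2c(OC)c(Cc3c(OC)c(CC4=C(O)C(C)(C)C(=O)C(C(=O)CC)=C4O)c(OC)cc3OC)c(OC)cc2OC)=C(O)C(C)(C)C1=O
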